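## Retrosynthetic overview

1. Target ⇐ global desilylation of a protected furofuran; the α-aryl-β-hydroxy ketone travels as a syn-1,3-diol acetonide and is oxidised second to last.
2. Furofuran (both tetrahydrofuran rings closed together, last of all rings) ⇐ tetraol ⇐ three-component conjugate addition–aldol of the right-half dithiane, (5R)-5-menthyloxyfuran-2(5H)-one and the left-half aldehyde.
3. Right half: the cis-dihydrobenzofuran ring (first ring formed) by enantioselective dirhodium-carbenoid C–H insertion of an aryldiazoacetate.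
4. Left half: Evans syn-aldol of an arylacetyl oxazolidinone with O-triisopropylsilyl vanillin sets the ketone α-centre.
5. All four arenes come from catechol via 4-bromoguaiacol; an aromatic Claisen rearrangement installs the two-carbon side chains of rings A and B.

**Assumption:** the SMILES is taken literally: pinoresinol-type furofuran (7S,8R,7'S,8'R, both aryl groups exo), dihydrobenzofuran 2S,3S (2-aryl and 3-hydroxymethyl cis), and S at the ketone α-carbon.

**Abbreviations:** TIPS = triisopropylsilyl; TBS = tert-butyldimethylsilyl; Men = (1R,2S,5R)-menthyl; ArG = 3-methoxy-4-(TIPS-oxy)phenyl; ArL = 4-(TBS-oxy)-3-methoxy-5-[(4R,5S)-4-ArG-2,2-dimethyl-1,3-dioxan-5-yl]phenyl; ArR = (2S,3S)-7-methoxy-2-ArG-3-(TIPS-oxymethyl)-2,3-dihydrobenzofuran-5-yl. Ring G1 = guaiacyl ring on the ketone, ring A = ring bearing the ketone side chain, ring B = benzo ring of the dihydrobenzofuran, ring G2 = guaiacyl ring on the dihydrobenzofuran.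

## Route

**Step 1**
Reactants: 1 catechol
Product: 2 2-methoxyphenol
Conditions: MeI (1.0 equiv), K2CO3, acetone, reflux
Reagents that add atoms: iodomethane, CI
Why: Williamson mono-O-methylation; the mono-anion alkylates once and guaiacol is separated from veratrole and catechol.

**Step 2**
Reactants: 2 2-methoxyphenol
Product: 3 4-bromo-2-methoxyphenol
Conditions: NBS, MeCN, 0 °C
Reagents that add atoms: N-bromosuccinimide, O=C1CCC(=O)N1Br
Why: electrophilic aromatic bromination directed para to the free hydroxyl, the stronger donor.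

**Step 3**
Reactants: 3 4-bromo-2-methoxyphenol
Product: 4 (4-bromo-2-methoxyphenoxy)triisopropylsilane
Conditions: TIPSCl, imidazole, DMF, rt
Reagents that add atoms: chlorotriisopropylsilane, CC(C)[Si](Cl)(C(C)C)C(C)C
Why: phenol silylation; the TIPS ether tolerates organolithiums, hydrides and mild acid.

**Step 4**
Reactants: 4 (4-bromo-2-methoxyphenoxy)triisopropylsilane
Product: 6 3-methoxy-4-(TIPS-oxy)benzaldehyde, via aryllithium 5 (not isolated)
Conditions: n-BuLi, THF, −78 °C; DMF; aq. NH4Cl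
Reagents that add atoms: N,N-dimethylformamide, CN(C)C=O
Why: bromine–lithium exchange followed by Bouveault formylation.

**Step 5**
Reactants: 6 3-methoxy-4-(TIPS-oxy)benzaldehyde
Product: 7 [3-methoxy-4-(TIPS-oxy)phenyl]methanol
Conditions: NaBH4, THF/MeOH (4:1), 0 °C; aq. NH4Cl
Reagents that add atoms: none
Why: borohydride reduction of the aryl aldehyde to the benzylic alcohol; the hindered aryl TIPS ether is untouched at 0 °C.

**Step 6**
Reactants: 3 4-bromo-2-methoxyphenol, 8 allyl bromide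
Product: 9 1-(allyloxy)-4-bromo-2-methoxybenzene
Conditions: K2CO3, acetone, reflux
Reagents that add atoms: none
Why: Williamson O-allylation of the phenol.

**Step 7**
Reactants: 9 1-(allyloxy)-4-bromo-2-methoxybenzene
Product: 11 2-allyl-4-bromo-6-methoxyphenol, via dienone 10 (not isolated)
Conditions: N,N-diethylaniline, 190 °C
Reagents that add atoms: none
Why: aromatic Claisen rearrangement to the only free ortho position (para is blocked by bromine), then tautomerisation.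

**Step 8**
Reactants: 11 2-allyl-4-bromo-6-methoxyphenol
Product: 12 (2-allyl-4-bromo-6-methoxyphenoxy)(tert-butyl)dimethylsilane
Conditions: TBSCl, imidazole, DMF, 40 °C
Reagents that add atoms: tert-butylchlorodimethylsilane, CC(C)(C)[Si](C)(C)Cl
Why: silylation of the flanked phenol; the doubly ortho-substituted aryl TBS ether is robust.

**Step 9**
Reactants: 12 (2-allyl-4-bromo-6-methoxyphenoxy)(tert-butyl)dimethylsilane
Product: 14 2-[5-bromo-2-(TBS-oxy)-3-methoxyphenyl]acetaldehyde, via secondary ozonide 13 (not isolated)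
Conditions: O3, CH2Cl2, −78 °C (stopped at alkene consumption); PPh3, −78 °C to rt
Reagents that add atoms: ozone, [O-][O+]=O
Why: ozonolysis of the terminal alkene with reductive work-up; the alkene reacts far faster than the arene at −78 °C.

**Step 10**
Reactants: 14 2-[5-bromo-2-(TBS-oxy)-3-methoxyphenyl]acetaldehyde
Product: 15 2-[5-bromo-2-(TBS-oxy)-3-methoxyphenyl]acetic acid
Conditions: NaClO2, NaH2PO4, 2-methyl-2-butene, t-BuOH/H2O, 0 °C to rt
Reagents that add atoms: sodium chlorite, [Na+].[O-]Cl=O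
Why: Pinnick oxidation, with the alkene scavenging hypochlorite so the electron-rich ring is not chlorinated.

**Step 11**
Reactants: 15 2-[5-bromo-2-(TBS-oxy)-3-methoxyphenyl]acetic acid
Product: 17 (4R)-4-benzyl-3-{2-[5-bromo-2-(TBS-oxy)-3-methoxyphenyl]acetyl}-1,3-oxazolidin-2-one, via mixed pivalic anhydride 16 (not isolated)
Conditions: PivCl, Et3N, THF, −20 °C; then (R)-4-benzyl-2-oxazolidinone, LiCl, −20 °C to rt
Reagents that add atoms: (R)-4-benzyl-1,3-oxazolidin-2-one, O=C1N[C@H](Cc2ccccc2)CO1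
Why: N-acylation of the Evans auxiliary through the mixed anhydride, which is attacked at the less hindered arylacetyl carbonyl.

**Step 12**
Reactants: 17 the arylacetyl imide, 6 3-methoxy-4-(TIPS-oxy)benzaldehyde
Product: 19 (4R)-4-benzyl-3-[(2R,3R)-2-(5-bromo-2-TBS-oxy-3-methoxyphenyl)-3-hydroxy-3-ArG-propanoyl]-1,3-oxazolidin-2-one, via boron enolate 18 (not isolated)
Conditions: Bu2BOTf, i-Pr2NEt, CH2Cl2, −78 to 0 °C; 6, −78 to 0 °C; pH 7 buffer, MeOH, H2O2, 0 °C
Reagents that add atoms: none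
Why: Evans syn-aldol; the Z-boron enolate reacts through a Zimmerman–Traxler chair on the face opposite the benzyl group, so the (R)-auxiliary sets both new centres as 2R,3R (the aryl-bearing centre becomes the S α-carbon of the ketone).

**Step 13**
Reactants: 19 the aldol adduct
Product: 20 (1R,2S)-2-(5-bromo-2-TBS-oxy-3-methoxyphenyl)-1-ArG-propane-1,3-diol
Conditions: LiBH4, MeOH (1.2 equiv), THF, 0 °C
Reagents that add atoms: none
Why: reductive cleavage of the imide to the primary alcohol without touching the α-aryl centre; the auxiliary is recovered.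

**Step 14**
Reactants: 20 the 1,3-diol
Product: 21 (4R,5S)-5-(5-bromo-2-TBS-oxy-3-methoxyphenyl)-4-ArG-2,2-dimethyl-1,3-dioxane
Conditions: 2,2-dimethoxypropane, pyridinium p-toluenesulfonate (cat.), CH2Cl2, rt
Reagents that add atoms: 2,2-dimethoxypropane, COC(C)(C)OC
Why: transacetalisation locks both hydroxyls as an acetonide that is stable to base, organolithiums and hydride.

**Step 15**
Reactants: 21 the bromo acetonide
Product: 23 4-(TBS-oxy)-3-methoxy-5-[(4R,5S)-4-ArG-2,2-dimethyl-1,3-dioxan-5-yl]benzaldehyde (ArL–CHO), via aryllithium 22 (not isolated)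
Conditions: n-BuLi, THF, −78 °C; DMF; aq. NH4Cl
Reagents that add atoms: N,N-dimethylformamide, CN(C)C=O
Why: bromine–lithium exchange outruns any deprotonation at −78 °C, and Bouveault formylation gives the left-half aldehyde.

**Step 16**
Reactants: 11 2-allyl-4-bromo-6-methoxyphenol, 7 [3-methoxy-4-(TIPS-oxy)phenyl]methanol
Product: 24 1-allyl-5-bromo-3-methoxy-2-(ArG-methoxy)benzene
Conditions: PPh3, diisopropyl azodicarboxylate, THF, 0 °C to rt
Reagents that add atoms: none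
Why: Mitsunobu etherification of the phenol with the primary benzylic alcohol, avoiding a labile electron-rich benzyl halide.

**Step 17**
Reactants: 24 the allyl benzyl ether
Product: 26 2-[5-bromo-3-methoxy-2-(ArG-methoxy)phenyl]acetaldehyde, via secondary ozonide 25 (not isolated)
Conditions: O3, CH2Cl2, −78 °C (stopped at alkene consumption); PPh3, −78 °C to rt
Reagents that add atoms: ozone, [O-][O+]=O
Why: chemoselective ozonolysis of the terminal alkene with reductive work-up.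

**Step 18**
Reactants: 26 the arylacetaldehyde
Product: 27 2-[5-bromo-3-methoxy-2-(ArG-methoxy)phenyl]acetic acid
Conditions: NaClO2, NaH2PO4, 2-methyl-2-butene, t-BuOH/H2O, 0 °C to rt
Reagents that add atoms: sodium chlorite, [Na+].[O-]Cl=O
Why: Pinnick oxidation.

**Step 19**
Reactants: 27 the arylacetic acid
Product: 28 methyl 2-[5-bromo-3-methoxy-2-(ArG-methoxy)phenyl]acetate
Conditions: Me3SiCHN2, toluene/MeOH, 0 °C
Reagents that add atoms: (trimethylsilyl)diazomethane, C[Si](C)(C)C=[N+]=[N-]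
Why: neutral methyl esterification that spares the aryl silyl ether.

**Step 20**
Reactants: 28 the methyl arylacetate
Product: 29 methyl 2-diazo-2-[5-bromo-3-methoxy-2-(ArG-methoxy)phenyl]acetate
Conditions: 4-acetamidobenzenesulfonyl azide, 1,8-diazabicyclo[5.4.0]undec-7-ene, MeCN, 0 °C to rt
Reagents that add atoms: 4-acetamidobenzenesulfonyl azide, CC(=O)Nc1ccc(cc1)S(=O)(=O)N=[N+]=[N-]
Why: Regitz diazo transfer to the acidic benzylic position of the arylacetate.

**Step 21**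
Reactants: 29 the aryldiazoacetate
Product: 30 methyl (2S,3R)-5-bromo-7-methoxy-2-ArG-2,3-dihydrobenzofuran-3-carboxylate (2,3-cis)
Conditions: Rh2(R-PTTL)4 (dirhodium tetrakis[N-phthaloyl-(R)-tert-leucinate], 1 mol%), toluene, −60 °C
Reagents that add atoms: none
Why: intramolecular carbenoid 1,5-C–H insertion into the activated benzylic O–CH2 bond is concerted and cis-selective; the chiral dirhodium carboxylate sets both C2 and C3, and the R-catalyst is chosen because the S-catalysts of this family give the mirror-image (2R) cis series, the sense being confirmed on the first batch.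

**Step 22**
Reactants: 30 the cis ester
Product: 31 [(2S,3S)-5-bromo-7-methoxy-2-ArG-2,3-dihydrobenzofuran-3-yl]methanol
Conditions: i-Bu2AlH, CH2Cl2, −78 to 0 °C; aq. potassium sodium tartrate
Reagents that add atoms: none
Why: non-basic hydride reduction removes the epimerisable ester α-proton problem and fixes the cis relationship.

**Step 23**
Reactants: 31 the cis alcohol
Product: 32 {[(2S,3S)-5-bromo-7-methoxy-2-ArG-2,3-dihydrobenzofuran-3-yl]methoxy}triisopropylsilane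
Conditions: TIPSCl, imidazole, DMF, rt
Reagents that add atoms: chlorotriisopropylsilane, CC(C)[Si](Cl)(C(C)C)C(C)C
Why: silylation of the primary alcohol with a group that survives Lewis acid, alkyllithium, hydride and dilute acid.

**Step 24**
Reactants: 32 the bromo dihydrobenzofuran
Product: 34 (2S,3S)-7-methoxy-2-ArG-3-(TIPS-oxymethyl)-2,3-dihydrobenzofuran-5-carbaldehyde (ArR–CHO), via aryllithium 33 (not isolated)
Conditions: n-BuLi, THF, −78 °C; DMF; aq. NH4Cl
Reagents that add atoms: N,N-dimethylformamide, CN(C)C=O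
Why: bromine–lithium exchange and Bouveault formylation.

**Step 25**
Reactants: 34 ArR–CHO
Product: 35 2-ArR-1,3-dithiane
Conditions: propane-1,3-dithiol, BF3·OEt2 (0.2 equiv), CH2Cl2, −20 to 0 °C
Reagents that add atoms: propane-1,3-dithiol, SCCCS
Why: Lewis-acid dithioacetalisation of the aromatic aldehyde gives the acyl-anion equivalent (Corey–Seebach umpolung).

**Step 26**
Reactants: 36 furfural
Product: 38 5-hydroxyfuran-2(5H)-one, via endoperoxide 37 (not isolated)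
Conditions: O2, visible light, 5,10,15,20-tetraphenylporphyrin (cat.), CH2Cl2/MeOH, 0 °C
Reagents that add atoms: oxygen, O=O
Why: singlet-oxygen [4+2] cycloaddition to the furan, then methanol-induced fragmentation of the endoperoxide with loss of the formyl carbon as methyl formate.

**Step 27**
Reactants: 38 5-hydroxyfuran-2(5H)-one
Product: 39 (5R)-5-[(1R,2S,5R)-menthyloxy]furan-2(5H)-one
Conditions: (−)-menthol, camphor-10-sulfonic acid (cat.), toluene, reflux (Dean–Stark); crystallisation from petroleum ether with acid re-equilibration of the mother liquor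
Reagents that add atoms: (1R,2S,5R)-menthol, CC(C)[C@@H]1CC[C@@H](C)C[C@H]1O
Why: acid-catalysed acetalisation gives both C5 epimers, and the 5R epimer is obtained pure by crystallisation-driven epimerisation.

**Step 28**
Reactants: 35 2-ArR-1,3-dithiane, 39 (5R)-5-menthyloxyfuran-2(5H)-one, 23 ArL–CHO
Product: 42 (3S,4R,5R)-3-[hydroxy(ArL)methyl]-4-(2-ArR-1,3-dithian-2-yl)-5-(menthyloxy)dihydrofuran-2(3H)-one (carbinol epimers), via lithiated dithiane 40 (not isolated), via lithium enolate 41 (not isolated)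
Conditions: n-BuLi, THF, −78 °C; 39, −78 °C; 23, −78 °C; AcOH, −78 °C
Reagents that add atoms: none
Why: tandem conjugate addition–aldol; the dithiane anion adds anti to the menthyloxy group (setting C4, the future C8'), and the enolate takes the aldehyde anti to the new C4 substituent (setting C3, the future C8), while the carbinol centre is left uncontrolled because it is ionised later.

**Step 29**
Reactants: 42 the dithiane adduct
Product: 43 (3S,4R,5R)-4-(ArR-carbonyl)-3-[hydroxy(ArL)methyl]-5-(menthyloxy)dihydrofuran-2(3H)-one (carbinol epimers)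
Conditions: MeI, CaCO3, MeCN/H2O (9:1), 45 °C
Reagents that add atoms: water, O
Why: alkylative dithiane hydrolysis under buffered, non-oxidising conditions; the aryl group stabilises the thionium ion, and silyl ethers, acetonide and acetal survive.

**Step 30**
Reactants: 43 the keto lactone
Product: 44 (2R,3R)-1-ArL-4-ArR-2,3-bis(hydroxymethyl)butane-1,4-diol (epimers at C1 and C4)
Conditions: LiAlH4, THF, 0 °C to rt; aq. work-up
Reagents that add atoms: none
Why: hydride reduces the ketone and opens the lactone acetal through two aldehydes to the 1,4-diol, releasing menthol; the two central stereocentres are untouched.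

**Step 31**
Reactants: 44 the tetraol
Product: 45 (1S,3aR,4S,6aR)-1-ArL-4-ArR-tetrahydro-1H,3H-furo[3,4-c]furan
Conditions: camphor-10-sulfonic acid (0.2 equiv), 4 Å molecular sieves, CH2Cl2, 0 °C to rt, stopped at full conversion
Reagents that add atoms: none
Why: double SN1 cyclodehydration; each para-oxygenated benzylic carbinol ionises and is captured 5-exo by the 1,4-related primary hydroxyl on the face that places the aryl group exo, so C7 and C7' are both set S convergently from the epimer mixture under kinetic control, relayed from the 8R,8'R centres.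

**Step 32**
Reactants: 45 the protected furofuran
Product: 46 (1R,2S)-1-ArG-2-{2-(TBS-oxy)-3-methoxy-5-[(1S,3aR,4S,6aR)-4-ArR-tetrahydro-1H,3H-furo[3,4-c]furan-1-yl]phenyl}propane-1,3-diol
Conditions: AcOH/THF/H2O (3:1:1), 40 °C
Reagents that add atoms: none
Why: mild hydrolysis of the strained 1,3-dioxane acetonide; aryl silyl ethers, the primary TIPS ether and the furofuran are stable to dilute acetic acid.

**Step 33**
Reactants: 46 the 1,3-diol
Product: 47 (1R,2S)-3-(TBS-oxy)-1-ArG-2-{2-(TBS-oxy)-3-methoxy-5-[(1S,3aR,4S,6aR)-4-ArR-tetrahydro-1H,3H-furo[3,4-c]furan-1-yl]phenyl}propan-1-ol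
Conditions: TBSCl (1.1 equiv), imidazole, CH2Cl2, 0 °C
Reagents that add atoms: tert-butylchlorodimethylsilane, CC(C)(C)[Si](C)(C)Cl
Why: selective silylation of the primary hydroxyl over the hindered secondary benzylic one.

**Step 34**
Reactants: 47 the secondary benzylic alcohol
Product: 48 (2S)-3-(TBS-oxy)-1-ArG-2-{2-(TBS-oxy)-3-methoxy-5-[(1S,3aR,4S,6aR)-4-ArR-tetrahydro-1H,3H-furo[3,4-c]furan-1-yl]phenyl}propan-1-one
Conditions: Dess–Martin periodinane, NaHCO3, CH2Cl2, 0 °C to rt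
Reagents that add atoms: none
Why: Dess–Martin oxidation is near-neutral, so the acidic α-aryl centre (S) is not enolised and the β-silyloxy group is not eliminated.

**Step 35**
Reactants: 48 the penta-silylated ketone
Product: 49 the target (CNP0174045.1)
Conditions: HF·pyridine, pyridine, THF, 0 °C to rt
Reagents that add atoms: none
Why: buffered acidic fluoride removes all five silyl groups without the basic conditions that would epimerise or dehydrate the α-aryl-β-hydroxy ketone.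

## Compound list

1 | catechol | Oc1ccccc1O | starting material
2 | 2-methoxyphenol | COc1ccccc1O | intermediate
3 | 4-bromo-2-methoxyphenol | COc1cc(Br)ccc1O | intermediate
4 | (4-bromo-2-methoxyphenoxy)triisopropylsilane | COc1cc(Br)ccc1O[Si](C(C)C)(C(C)C)C(C)C | intermediate
5 | [3-methoxy-4-(TIPS-oxy)phenyl]lithium | [Li]c1ccc(O[Si](C(C)C)(C(C)C)C(C)C)c(OC)c1 | intermediate
6 | 3-methoxy-4-(TIPS-oxy)benzaldehyde | COc1cc(C=O)ccc1O[Si](C(C)C)(C(C)C)C(C)C | intermediate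
7 | [3-methoxy-4-(TIPS-oxy)phenyl]methanol | COc1cc(CO)ccc1O[Si](C(C)C)(C(C)C)C(C)C | intermediate
8 | allyl bromide | C=CCBr | starting material
9 | 1-(allyloxy)-4-bromo-2-methoxybenzene | C=CCOc1ccc(Br)cc1OC | intermediate
10 | 6-allyl-4-bromo-2-methoxycyclohexa-2,4-dien-1-one (racemic) | O=C1C(CC=C)C=C(Br)C=C1OC | intermediate
11 | 2-allyl-4-bromo-6-methoxyphenol | C=CCc1cc(Br)cc(OC)c1O | intermediate
12 | (2-allyl-4-bromo-6-methoxyphenoxy)(tert-butyl)dimethylsilane | C=CCc1cc(Br)cc(OC)c1O[Si](C)(C)C(C)(C)C | intermediate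
13 | 3-[5-bromo-2-(TBS-oxy)-3-methoxybenzyl]-1,2,4-trioxolane | COc1cc(Br)cc(CC2OCOO2)c1O[Si](C)(C)C(C)(C)C | intermediate
14 | 2-[5-bromo-2-(TBS-oxy)-3-methoxyphenyl]acetaldehyde | O=CCc1cc(Br)cc(OC)c1O[Si](C)(C)C(C)(C)C | intermediate
15 | 2-[5-bromo-2-(TBS-oxy)-3-methoxyphenyl]acetic acid | OC(=O)Cc1cc(Br)cc(OC)c1O[Si](C)(C)C(C)(C)C | intermediate
16 | mixed anhydride of 15 with pivalic acid | CC(C)(C)C(=O)OC(=O)Cc1cc(Br)cc(OC)c1O[Si](C)(C)C(C)(C)C | intermediate
17 | (4R)-4-benzyl-3-{2-[5-bromo-2-(TBS-oxy)-3-methoxyphenyl]acetyl}-1,3-oxazolidin-2-one | O=C(Cc1cc(Br)cc(OC)c1O[Si](C)(C)C(C)(C)C)N1C(=O)OC[C@H]1Cc1ccccc1 | intermediate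
18 | Z-dibutylboron enolate of 17 | CCCCB(CCCC)O/C(=C\c1cc(Br)cc(OC)c1O[Si](C)(C)C(C)(C)C)N1C(=O)OC[C@H]1Cc1ccccc1 | intermediate
19 | (4R)-4-benzyl-3-[(2R,3R)-2-(5-bromo-2-TBS-oxy-3-methoxyphenyl)-3-hydroxy-3-ArG-propanoyl]-1,3-oxazolidin-2-one | Brc1cc(OC)c(O[Si](C)(C)C(C)(C)C)c(c1)[C@@H](C(=O)N1C(=O)OC[C@H]1Cc1ccccc1)[C@@H](O)c1ccc(O[Si](C(C)C)(C(C)C)C(C)C)c(OC)c1 | intermediate
20 | (1R,2S)-2-(5-bromo-2-TBS-oxy-3-methoxyphenyl)-1-ArG-propane-1,3-diol | Brc1cc(OC)c(O[Si](C)(C)C(C)(C)C)c(c1)[C@@H](CO)[C@@H](O)c1ccc(O[Si](C(C)C)(C(C)C)C(C)C)c(OC)c1 | intermediate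
21 | (4R,5S)-5-(5-bromo-2-TBS-oxy-3-methoxyphenyl)-4-ArG-2,2-dimethyl-1,3-dioxane | Brc1cc(OC)c(O[Si](C)(C)C(C)(C)C)c(c1)[C@H]1COC(C)(C)O[C@H]1c1ccc(O[Si](C(C)C)(C(C)C)C(C)C)c(OC)c1 | intermediate
22 | aryllithium from 21 (ArL–Li) | [Li]c1cc(OC)c(O[Si](C)(C)C(C)(C)C)c(c1)[C@H]1COC(C)(C)O[C@H]1c1ccc(O[Si](C(C)C)(C(C)C)C(C)C)c(OC)c1 | intermediate
23 | 4-(TBS-oxy)-3-methoxy-5-[(4R,5S)-4-ArG-2,2-dimethyl-1,3-dioxan-5-yl]benzaldehyde (ArL–CHO) | O=Cc1cc(OC)c(O[Si](C)(C)C(C)(C)C)c(c1)[C@H]1COC(C)(C)O[C@H]1c1ccc(O[Si](C(C)C)(C(C)C)C(C)C)c(OC)c1 | intermediate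
24 | 1-allyl-5-bromo-3-methoxy-2-(ArG-methoxy)benzene | C=CCc1cc(Br)cc(OC)c1OCc1ccc(O[Si](C(C)C)(C(C)C)C(C)C)c(OC)c1 | intermediate
25 | 3-[5-bromo-3-methoxy-2-(ArG-methoxy)benzyl]-1,2,4-trioxolane | COc1cc(Br)cc(CC2OCOO2)c1OCc1ccc(O[Si](C(C)C)(C(C)C)C(C)C)c(OC)c1 | intermediate
26 | 2-[5-bromo-3-methoxy-2-(ArG-methoxy)phenyl]acetaldehyde | O=CCc1cc(Br)cc(OC)c1OCc1ccc(O[Si](C(C)C)(C(C)C)C(C)C)c(OC)c1 | intermediate
27 | 2-[5-bromo-3-methoxy-2-(ArG-methoxy)phenyl]acetic acid | OC(=O)Cc1cc(Br)cc(OC)c1OCc1ccc(O[Si](C(C)C)(C(C)C)C(C)C)c(OC)c1 | intermediate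
28 | methyl 2-[5-bromo-3-methoxy-2-(ArG-methoxy)phenyl]acetate | COC(=O)Cc1cc(Br)cc(OC)c1OCc1ccc(O[Si](C(C)C)(C(C)C)C(C)C)c(OC)c1 | intermediate
29 | methyl 2-diazo-2-[5-bromo-3-methoxy-2-(ArG-methoxy)phenyl]acetate | COC(=O)C(=[N+]=[N-])c1cc(Br)cc(OC)c1OCc1ccc(O[Si](C(C)C)(C(C)C)C(C)C)c(OC)c1 | intermediate
30 | methyl (2S,3R)-5-bromo-7-methoxy-2-ArG-2,3-dihydrobenzofuran-3-carboxylate (cis) | Brc1cc(OC)c2c(c1)[C@@H](C(=O)OC)[C@@H](c1ccc(O[Si](C(C)C)(C(C)C)C(C)C)c(OC)c1)O2 | intermediate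
31 | [(2S,3S)-5-bromo-7-methoxy-2-ArG-2,3-dihydrobenzofuran-3-yl]methanol | Brc1cc(OC)c2c(c1)[C@@H](CO)[C@@H](c1ccc(O[Si](C(C)C)(C(C)C)C(C)C)c(OC)c1)O2 | intermediate
32 | {[(2S,3S)-5-bromo-7-methoxy-2-ArG-2,3-dihydrobenzofuran-3-yl]methoxy}triisopropylsilane | Brc1cc(OC)c2c(c1)[C@@H](CO[Si](C(C)C)(C(C)C)C(C)C)[C@@H](c1ccc(O[Si](C(C)C)(C(C)C)C(C)C)c(OC)c1)O2 | intermediate
33 | aryllithium from 32 (ArR–Li) | [Li]c1cc(OC)c2c(c1)[C@@H](CO[Si](C(C)C)(C(C)C)C(C)C)[C@@H](c1ccc(O[Si](C(C)C)(C(C)C)C(C)C)c(OC)c1)O2 | intermediate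
34 | (2S,3S)-7-methoxy-2-ArG-3-(TIPS-oxymethyl)-2,3-dihydrobenzofuran-5-carbaldehyde (ArR–CHO) | O=Cc1cc(OC)c2c(c1)[C@@H](CO[Si](C(C)C)(C(C)C)C(C)C)[C@@H](c1ccc(O[Si](C(C)C)(C(C)C)C(C)C)c(OC)c1)O2 | intermediate
35 | 2-ArR-1,3-dithiane | C1CSC(SC1)c1cc(OC)c2c(c1)[C@@H](CO[Si](C(C)C)(C(C)C)C(C)C)[C@@H](c1ccc(O[Si](C(C)C)(C(C)C)C(C)C)c(OC)c1)O2 | intermediate
36 | furfural | O=Cc1ccco1 | starting material
37 | furfural singlet-oxygen endoperoxide (racemic) | O=CC12C=CC(OO1)O2 | intermediate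
38 | 5-hydroxyfuran-2(5H)-one (racemic) | OC1OC(=O)C=C1 | intermediate
39 | (5R)-5-[(1R,2S,5R)-menthyloxy]furan-2(5H)-one | O=C1C=C[C@H](O[C@@H]2C[C@H](C)CC[C@H]2C(C)C)O1 | intermediate
40 | 2-lithio-2-ArR-1,3-dithiane | [Li]C1(SCCCS1)c1cc(OC)c2c(c1)[C@@H](CO[Si](C(C)C)(C(C)C)C(C)C)[C@@H](c1ccc(O[Si](C(C)C)(C(C)C)C(C)C)c(OC)c1)O2 | intermediate
41 | lithium enolate of the (4R,5R) Michael adduct | [Li]OC1=C[C@@H](C2(SCCCS2)c2cc(OC)c3c(c2)[C@@H](CO[Si](C(C)C)(C(C)C)C(C)C)[C@@H](c2ccc(O[Si](C(C)C)(C(C)C)C(C)C)c(OC)c2)O3)[C@H](O[C@@H]2C[C@H](C)CC[C@H]2C(C)C)O1 | intermediate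
42 | (3S,4R,5R)-3-[hydroxy(ArL)methyl]-4-(2-ArR-1,3-dithian-2-yl)-5-(menthyloxy)dihydrofuran-2(3H)-one, carbinol epimers | O=C1O[C@@H](O[C@@H]2C[C@H](C)CC[C@H]2C(C)C)[C@H](C2(SCCCS2)c2cc(OC)c3c(c2)[C@@H](CO[Si](C(C)C)(C(C)C)C(C)C)[C@@H](c2ccc(O[Si](C(C)C)(C(C)C)C(C)C)c(OC)c2)O3)[C@H]1C(O)c1cc(OC)c(O[Si](C)(C)C(C)(C)C)c(c1)[C@H]1COC(C)(C)O[C@H]1c1ccc(O[Si](C(C)C)(C(C)C)C(C)C)c(OC)c1 | intermediate
43 | (3S,4R,5R)-4-(ArR-carbonyl)-3-[hydroxy(ArL)methyl]-5-(menthyloxy)dihydrofuran-2(3H)-one, carbinol epimers | O=C1O[C@@H](O[C@@H]2C[C@H](C)CC[C@H]2C(C)C)[C@H](C(=O)c2cc(OC)c3c(c2)[C@@H](CO[Si](C(C)C)(C(C)C)C(C)C)[C@@H](c2ccc(O[Si](C(C)C)(C(C)C)C(C)C)c(OC)c2)O3)[C@H]1C(O)c1cc(OC)c(O[Si](C)(C)C(C)(C)C)c(c1)[C@H]1COC(C)(C)O[C@H]1c1ccc(O[Si](C(C)C)(C(C)C)C(C)C)c(OC)c1 | intermediate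
44 | (2R,3R)-1-ArL-4-ArR-2,3-bis(hydroxymethyl)butane-1,4-diol, epimers at C1 and C4 | OC[C@H](C(O)c1cc(OC)c2c(c1)[C@@H](CO[Si](C(C)C)(C(C)C)C(C)C)[C@@H](c1ccc(O[Si](C(C)C)(C(C)C)C(C)C)c(OC)c1)O2)[C@H](CO)C(O)c1cc(OC)c(O[Si](C)(C)C(C)(C)C)c(c1)[C@H]1COC(C)(C)O[C@H]1c1ccc(O[Si](C(C)C)(C(C)C)C(C)C)c(OC)c1 | intermediate
45 | (1S,3aR,4S,6aR)-1-ArL-4-ArR-tetrahydro-1H,3H-furo[3,4-c]furan | COc1cc(ccc1O[Si](C(C)C)(C(C)C)C(C)C)[C@@H]1OC(C)(C)OC[C@@H]1c1cc(cc(OC)c1O[Si](C)(C)C(C)(C)C)[C@H]1OC[C@H]2[C@@H]1CO[C@@H]2c1cc(OC)c2c(c1)[C@@H](CO[Si](C(C)C)(C(C)C)C(C)C)[C@@H](c1ccc(O[Si](C(C)C)(C(C)C)C(C)C)c(OC)c1)O2 | intermediate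
46 | (1R,2S)-1-ArG-2-{2-(TBS-oxy)-3-methoxy-5-[(1S,3aR,4S,6aR)-4-ArR-furofuran-1-yl]phenyl}propane-1,3-diol | COc1cc(ccc1O[Si](C(C)C)(C(C)C)C(C)C)[C@H](O)[C@H](CO)c1cc(cc(OC)c1O[Si](C)(C)C(C)(C)C)[C@H]1OC[C@H]2[C@@H]1CO[C@@H]2c1cc(OC)c2c(c1)[C@@H](CO[Si](C(C)C)(C(C)C)C(C)C)[C@@H](c1ccc(O[Si](C(C)C)(C(C)C)C(C)C)c(OC)c1)O2 | intermediate
47 | primary TBS ether of 46 (1R,2S) | COc1cc(ccc1O[Si](C(C)C)(C(C)C)C(C)C)[C@H](O)[C@H](CO[Si](C)(C)C(C)(C)C)c1cc(cc(OC)c1O[Si](C)(C)C(C)(C)C)[C@H]1OC[C@H]2[C@@H]1CO[C@@H]2c1cc(OC)c2c(c1)[C@@H](CO[Si](C(C)C)(C(C)C)C(C)C)[C@@H](c1ccc(O[Si](C(C)C)(C(C)C)C(C)C)c(OC)c1)O2 | intermediate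
48 | (2S)-ketone, penta-silylated target | COc1cc(ccc1O[Si](C(C)C)(C(C)C)C(C)C)C(=O)[C@H](CO[Si](C)(C)C(C)(C)C)c1cc(cc(OC)c1O[Si](C)(C)C(C)(C)C)[C@H]1OC[C@H]2[C@@H]1CO[C@@H]2c1cc(OC)c2c(c1)[C@@H](CO[Si](C(C)C)(C(C)C)C(C)C)[C@@H](c1ccc(O[Si](C(C)C)(C(C)C)C(C)C)c(OC)c1)O2 | intermediate
49 | (2S)-3-hydroxy-1-(4-hydroxy-3-methoxyphenyl)-2-{2-hydroxy-5-[(1S,3aR,4S,6aR)-4-[(2S,3S)-2-(4-hydroxy-3-methoxyphenyl)-3-(hydroxymethyl)-7-methoxy-2,3-dihydrobenzofuran-5-yl]tetrahydro-1H,3H-furo[3,4-c]furan-1-yl]-3-methoxyphenyl}propan-1-one | COc1cc(C(=O)[C@H](CO)c2cc([C@H]3OC[C@H]4[C@@H]3CO[C@@H]4c3cc(OC)c4c(c3)[C@@H](CO)[C@@H](c3ccc(O)c(OC)c3)O4)cc(OC)c2O)ccc1O | target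

## Step count and risks

Total step count: 35.
Longest linear sequence: 23 steps (1, 2, 3, 6, 7, 16–25, 28–35; the branch 1–5 that feeds alcohol 7 into step 16 is equally long). The left-half aldehyde 23 is reached in 13 steps (1–3, 6–15) and the butenolide 39 in 2.

The three steps most likely to fail:

**Step 21 (C–H insertion: cis/trans ratio, enantioselectivity and sense of induction on this substituted substrate).** The fallback sets out from diol 20, which already has the required configuration, and comes back at bromide 32. TIPSCl and imidazole silylate the primary hydroxyl to give the primary TIPS ether F1. Cs2CO3 in MeOH/THF then removes both aryl silyl groups to give the bis-phenol F2. TIPSCl and imidazole at 0 °C re-silylate only the unhindered guaiacyl phenol, giving the mono-phenol F3. PPh3 and diisopropyl azodicarboxylate in toluene at 0 °C close the ring by Mitsunobu SN2 displacement of the benzylic hydroxyl by the flanked phenol, with inversion ((1R,2S) to (2S,3S)), giving 32. The weakness of this path is partial SN1 leakage to the trans isomer at the electron-rich benzylic carbon.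

**Step 28 (one-pot three-component coupling of two advanced fragments).** The fallback sets out from dithiane 35 and butenolide 39 and comes back at adduct 42. The conjugate addition is run alone and quenched with NH4Cl, and the (4R,5R) Michael adduct F4 is isolated and purified. It is then re-enolised with LiN(i-Pr)2 in THF at −78 °C to the enolate 41 and treated with aldehyde 23, so the aldehyde never meets unreacted dithiane anion or butenolide and each stage can be optimised separately.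

**Step 31 (acid-mediated double ring closure in the presence of the acetonide and the cis-dihydrobenzofuran).** The fallback sets out from tetraol 44 and comes back at furofuran 45 without Brønsted acid. TESCl (2.1 equiv) and imidazole at −40 °C cap the two primary hydroxyls to give the bis(triethylsilyl) ether F5. MsCl and Et3N in CH2Cl2 (−20 °C to rt) then convert the two benzylic hydroxyls into mesylates that ionise under basic conditions. The silyl ether oxygens capture the cations 5-exo with loss of the triethylsilyl groups, giving the same exo,exo product 45.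

## Further compounds

F1 | step 21 | (1R,2S)-2-(5-bromo-2-TBS-oxy-3-methoxyphenyl)-1-ArG-3-(TIPS-oxy)propan-1-ol | Brc1cc(OC)c(O[Si](C)(C)C(C)(C)C)c(c1)[C@@H](CO[Si](C(C)C)(C(C)C)C(C)C)[C@@H](O)c1ccc(O[Si](C(C)C)(C(C)C)C(C)C)c(OC)c1
F2 | step 21 | 4-bromo-2-[(1R,2S)-1-hydroxy-1-(4-hydroxy-3-methoxyphenyl)-3-(TIPS-oxy)propan-2-yl]-6-methoxyphenol | Brc1cc(OC)c(O)c(c1)[C@@H](CO[Si](C(C)C)(C(C)C)C(C)C)[C@@H](O)c1ccc(O)c(OC)c1
F3 | step 21 | 4-bromo-2-[(1R,2S)-1-hydroxy-1-ArG-3-(TIPS-oxy)propan-2-yl]-6-methoxyphenol | Brc1cc(OC)c(O)c(c1)[C@@H](CO[Si](C(C)C)(C(C)C)C(C)C)[C@@H](O)c1ccc(O[Si](C(C)C)(C(C)C)C(C)C)c(OC)c1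
F4 | step 28 | (4R,5R)-4-(2-ArR-1,3-dithian-2-yl)-5-(menthyloxy)dihydrofuran-2(3H)-one | O=C1O[C@@H](O[C@@H]2C[C@H](C)CC[C@H]2C(C)C)[C@H](C2(SCCCS2)c2cc(OC)c3c(c2)[C@@H](CO[Si](C(C)C)(C(C)C)C(C)C)[C@@H](c2ccc(O[Si](C(C)C)(C(C)C)C(C)C)c(OC)c2)O3)C1
F5 | step 31 | (2R,3R)-1-ArL-4-ArR-2,3-bis[(triethylsilyloxy)methyl]butane-1,4-diol, epimers at C1 and C4 | CC[Si](CC)(CC)OC[C@H](C(O)c1cc(OC)c2c(c1)[C@@H](CO[Si](C(C)C)(C(C)C)C(C)C)[C@@H](c1ccc(O[Si](C(C)C)(C(C)C)C(C)C)c(OC)c1)O2)[C@H](CO[Si](CC)(CC)CC)C(O)c1cc(OC)c(O[Si](C)(C)C(C)(C)C)c(c1)[C@H]1COC(C)(C)O[C@H]1c1ccc(O[Si](C(C)C)(C(C)C)C(C)C)c(OC)c1
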